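**Retrosynthetic overview**

1. The target comes from its tert-butyl ester by acidolysis; the dihydropyranone is the only ring and is closed in the step before, on the complete carbon chain.
2. Ring: both O1–C2 and C3–C4 are cut, giving a 3-oxoacyl ketene (from the acyl Meldrum's acid of the full diene acid) and methyl (R)-3-hydroxybutanoate; forward, O-acylation by the ketene and Dieckmann closure run in one flask.
3. Diene acid: Suzuki–Miyaura bond between the ester-bearing carbon and the (E)-alkenyl carbon, from a (Z)-2-bromoenoate and the alkenylborane of (R)-4-methylhept-6-ynoic acid.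
4. The bromoenoate comes from (S)-2-methylbutan-1-ol (oxidation, bromo-ylide Wittig); the alkynoic acid comes from (R)-citronellal (Ohira–Bestmann homologation, then ozonolysis/chlorite).
5. All three stereocentres are bought from the chiral pool and never touched; both alkene geometries are fixed in the coupling partners.

Assumption: the acyl-dihydropyranone is taken to arise in nature as acyl tetronates do, by transfer of a polyketide 3-oxoacyl unit to the hydroxyl of an (R)-3-hydroxybutyryl unit and Dieckmann (Claisen) ring closure with release of the carrier; the route copies this order, with an acylketene as acyl donor and methoxide as the leaving carrier.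

**Route**

Step 1
Reactants: 1 (S)-2-methylbutan-1-ol
Product: 2 (S)-2-methylbutanal
Conditions: TEMPO (1 mol%), KBr (10 mol%), NaOCl (1.1 equiv), NaHCO3, CH2Cl2/H2O, 0 °C
Reagents that add atoms: none
Why: Anelli oxidation (TEMPO/NaOCl) stops at the aldehyde in the buffered two-phase system at 0 °C and is the standard way to make this α-branched aldehyde without loss of configuration; the dried CH2Cl2 solution is used at once.

Step 2
Reactants: 2 (S)-2-methylbutanal; 3 tert-butyl (triphenylphosphoranylidene)acetate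
Product: 5 tert-butyl (2Z,4S)-2-bromo-4-methylhex-2-enoate, via bromo ylide 4 (not isolated)
Conditions: 3, NBS (1.0 equiv), CH2Cl2, −20 °C; then 2, −20 °C → rt
Reagents that add atoms: N-bromosuccinimide (NBS), BrN1C(=O)CCC1=O
Why: NBS brominates the stabilised ylide and the succinimide anion deprotonates the bromophosphonium ion to bromo ylide 4, whose Wittig reaction puts the ester trans to the alkyl group and so gives the (Z)-2-bromoenoate under base-free conditions that leave the α-stereocentre of 2 alone.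

Step 3
Reactants: 6 (R)-citronellal [(3R)-3,7-dimethyloct-6-enal]
Product: 7 (4R)-4,8-dimethylnon-7-en-1-yne
Conditions: Ohira–Bestmann reagent (1.2 equiv), K2CO3 (2 equiv), MeOH, 0 °C → rt
Reagents that add atoms: dimethyl (1-diazo-2-oxopropyl)phosphonate (Ohira–Bestmann reagent), CC(=O)C(=[N+]=[N-])P(=O)(OC)OC
Why: Ohira–Bestmann (Seyferth–Gilbert) homologation turns the aldehyde into the terminal alkyne under mild carbonate/methanol conditions, and the stereocentre, β to the carbonyl, cannot epimerise.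

Step 4
Reactants: 7 (4R)-4,8-dimethylnon-7-en-1-yne
Product: 9 (4R)-4-methylhept-6-ynoic acid, via ynal 8 (not isolated)
Conditions: O3, MeCN/H2O (9:1), 0 °C; N2 purge; then NaClO2 (2 equiv), NaH2PO4, rt
Reagents that add atoms: ozone, [O-][O+]=O; water, O; sodium chlorite, [Na+].[O-]Cl=O
Why: ozonolysis cleaves the electron-rich trisubstituted alkene far faster than the terminal alkyne, the aqueous medium gives aldehyde 8 and H2O2 directly, and Pinnick-type chlorite oxidation (H2O2 as hypochlorite scavenger) in the same flask gives the acid.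

Step 5
Reactants: 9 (4R)-4-methylhept-6-ynoic acid; 5 tert-butyl (2Z,4S)-2-bromo-4-methylhex-2-enoate
Product: 11 (4R,6E,8E,10S)-8-(tert-butoxycarbonyl)-4,10-dimethyldodeca-6,8-dienoic acid, via alkenylborane 10 (not isolated)
Conditions: Cy2BH (2.1 equiv, made from BH3·SMe2 and cyclohexene), THF, 0 °C → rt; then 5, Pd(PPh3)4 (5 mol%), 2 M aq NaOH, THF, 60 °C; 1 M HCl
Reagents that add atoms: none
Why: the first equivalent of Cy2BH is spent on the carboxylic acid (an acyloxyborane that dialkylboranes do not reduce further), the second adds syn and anti-Markovnikov to the alkyne, and Suzuki–Miyaura coupling of the (E)-alkenylborane with the (Z)-bromoenoate on zerovalent palladium goes with retention at both carbons, so both diene geometries are set here.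

Step 6
Reactants: 11 (4R,6E,8E,10S)-8-(tert-butoxycarbonyl)-4,10-dimethyldodeca-6,8-dienoic acid; 12 Meldrum's acid (2,2-dimethyl-1,3-dioxane-4,6-dione)
Product: 13 tert-butyl (2E,4S)-2-[(1E,4R)-7-(2,2-dimethyl-4,6-dioxo-1,3-dioxan-5-ylidene)-7-hydroxy-4-methylhept-1-en-1-yl]-4-methylhex-2-enoate
Conditions: DCC (1.1 equiv), DMAP (1.5 equiv), CH2Cl2, 0 °C → rt; filter, wash with aq KHSO4
Reagents that add atoms: none
Why: carbodiimide-mediated C-acylation of Meldrum's acid (Oikawa–Yonemitsu) takes the only free carboxylic acid and gives the enolised acyl Meldrum's acid as a stable ketene precursor, the hindered tert-butyl dienoate being inert.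

Step 7
Reactants: 13 the acyl Meldrum's acid of step 6; 14 methyl (R)-3-hydroxybutanoate
Product: 17 tert-butyl (2E,4S)-2-[(1E,4R)-7-[(6R)-4-hydroxy-6-methyl-2-oxo-5,6-dihydro-2H-pyran-3-yl]-4-methyl-7-oxohept-1-en-1-yl]-4-methylhex-2-enoate, via acylketene 15 (not isolated), via keto ester 16 (not isolated)
Conditions: 14 (1.05 equiv), toluene, 90 °C; then KOtBu (1.3 equiv), THF, 0 °C → rt; 1 M HCl
Reagents that add atoms: none
Why: Proposed new method: thermal retro-[4+2] loss of acetone and CO2 from 13 gives acylketene 15, the secondary hydroxyl of 14 captures it (Oikawa–Yonemitsu β-keto ester synthesis) to give 16, and the doubly stabilised potassium enolate of 16 closes the ring by 6-exo Dieckmann attack on the methyl ester, driven by formation of the strongly acidic tricarbonyl enolate, which also makes the acyloxy group a poor leaving group for β-elimination; the closest known reaction is the Lacey–Dieckmann cyclisation to 3-acyl tetronic and tetramic acids, and C6 keeps the (R) configuration of 14 because its C–O bond is never broken.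

Step 8
Reactants: 17 the tert-butyl ester of step 7
Product: 18 (2E,4S)-2-[(1E,4R)-7-[(6R)-4-hydroxy-6-methyl-2-oxo-5,6-dihydro-2H-pyran-3-yl]-4-methyl-7-oxohept-1-en-1-yl]-4-methylhex-2-enoic acid (target)
Conditions: TFA/CH2Cl2 (1:4), 0 °C → rt
Reagents that add atoms: none
Why: acid-catalysed tert-butyl ester cleavage (loss of isobutene) leaves the lactone, the acidic tricarbonyl unit and the diene untouched and involves no stereocentre.

**Compound list**

1 | (S)-2-methylbutan-1-ol | CC[C@H](C)CO | starting material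
2 | (S)-2-methylbutanal | CC[C@H](C)C=O | intermediate
3 | tert-butyl (triphenylphosphoranylidene)acetate | CC(C)(C)OC(=O)C=P(c1ccccc1)(c1ccccc1)c1ccccc1 | starting material
4 | tert-butyl bromo(triphenylphosphoranylidene)acetate (bromo ylide) | CC(C)(C)OC(=O)C(Br)=P(c1ccccc1)(c1ccccc1)c1ccccc1 | intermediate (not isolated)
5 | tert-butyl (2Z,4S)-2-bromo-4-methylhex-2-enoate | CC[C@H](C)/C=C(\Br)C(=O)OC(C)(C)C | intermediate
6 | (R)-citronellal, (3R)-3,7-dimethyloct-6-enal | C[C@H](CCC=C(C)C)CC=O | starting material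
7 | (4R)-4,8-dimethylnon-7-en-1-yne | C[C@H](CCC=C(C)C)CC#C | intermediate
8 | (4R)-4-methylhept-6-ynal | C[C@H](CCC=O)CC#C | intermediate (not isolated)
9 | (4R)-4-methylhept-6-ynoic acid | C[C@H](CCC(=O)O)CC#C | intermediate
10 | dicyclohexylboryl (4R,6E)-7-(dicyclohexylboryl)-4-methylhept-6-enoate | C[C@H](CCC(=O)OB(C1CCCCC1)C1CCCCC1)C/C=C/B(C1CCCCC1)C1CCCCC1 | intermediate (not isolated)
11 | (4R,6E,8E,10S)-8-(tert-butoxycarbonyl)-4,10-dimethyldodeca-6,8-dienoic acid | CC[C@H](C)/C=C(\C=C\C[C@H](C)CCC(=O)O)C(=O)OC(C)(C)C | intermediate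
12 | Meldrum's acid, 2,2-dimethyl-1,3-dioxane-4,6-dione | CC1(C)OC(=O)CC(=O)O1 | starting material
13 | tert-butyl (2E,4S)-2-[(1E,4R)-7-(2,2-dimethyl-4,6-dioxo-1,3-dioxan-5-ylidene)-7-hydroxy-4-methylhept-1-en-1-yl]-4-methylhex-2-enoate | CC[C@H](C)/C=C(\C=C\C[C@H](C)CCC(O)=C1C(=O)OC(C)(C)OC1=O)C(=O)OC(C)(C)C | intermediate
14 | methyl (R)-3-hydroxybutanoate | C[C@@H](O)CC(=O)OC | starting material
15 | tert-butyl (2E,4S)-4-methyl-2-[(1E,4R)-4-methyl-7,9-dioxonona-1,8-dien-1-yl]hex-2-enoate (acylketene) | CC[C@H](C)/C=C(\C=C\C[C@H](C)CCC(=O)C=C=O)C(=O)OC(C)(C)C | intermediate (not isolated)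
16 | (2R)-4-methoxy-4-oxobutan-2-yl (6R,8E,10E,12S)-10-(tert-butoxycarbonyl)-6,12-dimethyl-3-oxotetradeca-8,10-dienoate | CC[C@H](C)/C=C(\C=C\C[C@H](C)CCC(=O)CC(=O)O[C@H](C)CC(=O)OC)C(=O)OC(C)(C)C | intermediate (not isolated)
17 | tert-butyl (2E,4S)-2-[(1E,4R)-7-[(6R)-4-hydroxy-6-methyl-2-oxo-5,6-dihydro-2H-pyran-3-yl]-4-methyl-7-oxohept-1-en-1-yl]-4-methylhex-2-enoate | CC[C@H](C)/C=C(\C=C\C[C@H](C)CCC(=O)C1=C(O)C[C@@H](C)OC1=O)C(=O)OC(C)(C)C | intermediate
18 | (2E,4S)-2-[(1E,4R)-7-[(6R)-4-hydroxy-6-methyl-2-oxo-5,6-dihydro-2H-pyran-3-yl]-4-methyl-7-oxohept-1-en-1-yl]-4-methylhex-2-enoic acid | CC[C@H](C)/C=C(\C=C\C[C@H](C)CCC(=O)C1=C(O)C[C@@H](C)OC1=O)C(=O)O | target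

**Step count and risks**

Total steps: 8. Longest linear sequence: 6 (steps 3 to 8, from citronellal 6 to target 18).

Steps most likely to fail:

- **Step 7 (ketene capture/Dieckmann cascade).** The 3-acyloxy ester may eliminate to methyl crotonate, six-ring Dieckmann closure is slower than the tetronate case, and KOtBu could reach the γ-hydrogen of the dienoate. Fallback: the lactone is built first and the acyl group is moved onto it. Methyl (R)-3-hydroxybutanoate 14 is condensed with the lithium enolate of tert-butyl acetate (LiN(iPr)2, THF, −78 → −20 °C) to tert-butyl (5R)-5-hydroxy-3-oxohexanoate F1. TFA/CH2Cl2 closes this to (6R)-4-hydroxy-6-methyl-5,6-dihydro-2H-pyran-2-one F2. Acid 11 is then coupled to F2 with DCC and catalytic DMAP to the enol ester (6R)-6-methyl-2-oxo-5,6-dihydro-2H-pyran-4-yl (4R,6E,8E,10S)-8-(tert-butoxycarbonyl)-4,10-dimethyldodeca-6,8-dienoate F3. A full equivalent of DMAP shifts the acyl group from O4 to C3 (Fries-type acyl migration). This fallback sets out from 11 (lactone partner from 14), bypasses 13, and comes back at 17.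

- **Step 5 (hydroboration of the free acid and one-flask Suzuki coupling).** The acid may consume or divert the borane, and the borinic acid by-products may disturb the coupling. Fallback: the isopropylidene group is kept as the masked acid through the coupling. Enyne 7 is hydroborated with pinacolborane (Cp2Zr(H)Cl 5 mol%, Et3N, 60 °C) to 2-[(1E,4R)-4,8-dimethylnona-1,7-dien-1-yl]-4,4,5,5-tetramethyl-1,3,2-dioxaborolane F4. Suzuki coupling with 5 (PdCl2(dppf), K3PO4, THF/H2O, 50 °C) gives tert-butyl (2E,4S)-2-[(1E,4R)-4,8-dimethylnona-1,7-dien-1-yl]-4-methylhex-2-enoate F5. mCPBA (NaHCO3, CH2Cl2, 0 °C) epoxidises only the electron-rich trisubstituted alkene to tert-butyl (2E,4S)-2-[(1E,4R)-6-(3,3-dimethyloxiran-2-yl)-4-methylhex-1-en-1-yl]-4-methylhex-2-enoate F6. H5IO6 (THF/H2O) cleaves the epoxide to tert-butyl (2E,4S)-4-methyl-2-[(1E,4R)-4-methyl-7-oxohept-1-en-1-yl]hex-2-enoate F7. NaClO2/NaH2PO4/2-methylbut-2-ene then gives the acid. This fallback sets out from 7 (with 5) and comes back at 11.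

- **Step 2 (bromo-ylide Wittig).** The Z:E ratio with an α-branched aliphatic aldehyde may be modest, and 2 may partly racemise. Fallback: the bromine is installed after the olefination. Aldehyde 2 and tert-butyl diethylphosphonoacetate (LiCl, DBU, MeCN; Masamune–Roush Horner–Wadsworth–Emmons) give tert-butyl (2E,4S)-4-methylhex-2-enoate F8. Br2 in CH2Cl2 at 0 °C gives tert-butyl (4S)-2,3-dibromo-4-methylhexanoate F9. Et3N removes HBr by way of the ester enolate to give the more stable (Z)-2-bromoenoate. This fallback sets out from 2 and comes back at 5.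

**Further compounds**

F1 | step 7 | tert-butyl (5R)-5-hydroxy-3-oxohexanoate | C[C@@H](O)CC(=O)CC(=O)OC(C)(C)C
F2 | step 7 | (6R)-4-hydroxy-6-methyl-5,6-dihydro-2H-pyran-2-one | C[C@@H]1CC(O)=CC(=O)O1
F3 | step 7 | (6R)-6-methyl-2-oxo-5,6-dihydro-2H-pyran-4-yl (4R,6E,8E,10S)-8-(tert-butoxycarbonyl)-4,10-dimethyldodeca-6,8-dienoate | CC[C@H](C)/C=C(\C=C\C[C@H](C)CCC(=O)OC1=CC(=O)O[C@H](C)C1)C(=O)OC(C)(C)C
F4 | step 5 | 2-[(1E,4R)-4,8-dimethylnona-1,7-dien-1-yl]-4,4,5,5-tetramethyl-1,3,2-dioxaborolane | C[C@H](CCC=C(C)C)C/C=C/B1OC(C)(C)C(C)(C)O1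
F5 | step 5 | tert-butyl (2E,4S)-2-[(1E,4R)-4,8-dimethylnona-1,7-dien-1-yl]-4-methylhex-2-enoate | CC[C@H](C)/C=C(\C=C\C[C@H](C)CCC=C(C)C)C(=O)OC(C)(C)C
F6 | step 5 | tert-butyl (2E,4S)-2-[(1E,4R)-6-(3,3-dimethyloxiran-2-yl)-4-methylhex-1-en-1-yl]-4-methylhex-2-enoate (both configurations at the oxirane carbon) | CC[C@H](C)/C=C(\C=C\C[C@H](C)CCC1OC1(C)C)C(=O)OC(C)(C)C
F7 | step 5 | tert-butyl (2E,4S)-4-methyl-2-[(1E,4R)-4-methyl-7-oxohept-1-en-1-yl]hex-2-enoate | CC[C@H](C)/C=C(\C=C\C[C@H](C)CCC=O)C(=O)OC(C)(C)C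
F8 | step 2 | tert-butyl (2E,4S)-4-methylhex-2-enoate | CC[C@H](C)/C=C/C(=O)OC(C)(C)C
F9 | step 2 | tert-butyl (4S)-2,3-dibromo-4-methylhexanoate (mixture at C2 and C3) | CC[C@H](C)C(Br)C(Br)C(=O)OC(C)(C)C
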